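**Retrosynthetic overview**
1. Target 25 comes from (S)-flavanone tetraacetate 24 by neutral, enzymatic removal of four acetyl groups.
2. 24 comes from acid 22 by cutting C4–C4a (intramolecular Friedel–Crafts acylation), which closes the pyranone ring C, the only ring built in the route (rings A and B are bought). The feature used: in ring A the ether oxygen O1 sits on C8a, whose ortho carbons are C8 (already carrying the C5 side chain) and C4a (free, and para to the C7 oxygen), so the acyl carbon C4 has one site to attack.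
3. 22 comes from forming O1–C2 by Mitsunobu inversion of (R)-β-hydroxy tert-butyl ester 19 (asymmetric transfer hydrogenation of keto ester 18) with the C2v-symmetric 2-alkylresorcinol 13.
4. 13 comes from forming the aryl–CH2 bond (the future C8 substituent) by allylation of 2-lithiated resorcinol bis-MOM ether with Z-allylic bromide 7.
5. 7 comes from propargyl alcohol; copper-catalysed anti-carbomagnesiation fixes the Z olefin.

Key step: step 15

Remark: the THP acetal carbon in 4–7 and 11 is racemic and is removed in step 7; the sense of the transfer hydrogenation in step 11 is assigned by analogy with aryl alkyl ketones and is to be confirmed on 19 before it is used.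

**Step 1**
Reactants: 1 propargyl alcohol
Product: 3 (Z)-3-iodo-2-methylprop-2-en-1-ol, via alkenylmagnesium alkoxide 2 (not isolated)
Conditions: MeMgBr (2.5 equiv), CuI (10 mol%), THF, −10 °C → rt; then I2, −78 → 0 °C
Reagents that add atoms: methylmagnesium bromide, C[Mg]Br; iodine, II
Why: Copper-catalysed anti-carbomagnesiation of the propargylic alkoxide (Normant/Duboudin type) places methyl on C2 and magnesium on C3 inside a five-membered chelate, so iodinolysis with retention should give iodine cis to CH2OH, the Z geometry the side chain needs.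

**Step 2**
Reactants: 3 (Z)-3-iodo-2-methylprop-2-en-1-ol
Product: 4 2-{[(Z)-3-iodo-2-methylprop-2-en-1-yl]oxy}tetrahydro-2H-pyran
Conditions: 3,4-dihydro-2H-pyran, PPTS (cat.), CH2Cl2, rt
Reagents that add atoms: 3,4-dihydro-2H-pyran, C1=COCCC1
Why: Acid-catalysed acetalisation (THP protection) masks the hydroxyl for the lithiation with a group that cannot migrate to carbon and that later leaves together with the aryl MOM ethers.

**Step 3**
Reactants: 4 2-{[(Z)-3-iodo-2-methylprop-2-en-1-yl]oxy}tetrahydro-2H-pyran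
Product: 6 (Z)-3-methyl-4-(tetrahydro-2H-pyran-2-yloxy)but-2-en-1-ol, via alkenyllithium 5 (not isolated)
Conditions: t-BuLi (2.1 equiv), Et2O, −78 °C; paraformaldehyde, −78 °C → rt
Reagents that add atoms: paraformaldehyde (as formaldehyde), C=O
Why: Iodine–lithium exchange of an alkenyl iodide proceeds with retention and the alkenyllithium adds to formaldehyde (hydroxymethylation), so the Z geometry should be carried into the allylic alcohol.

**Step 4**
Reactants: 6 (Z)-3-methyl-4-(tetrahydro-2H-pyran-2-yloxy)but-2-en-1-ol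
Product: 7 2-{[(Z)-4-bromo-2-methylbut-2-en-1-yl]oxy}tetrahydro-2H-pyran
Conditions: CBr4, PPh3, CH2Cl2, −20 → 0 °C; used directly
Reagents that add atoms: carbon tetrabromide, BrC(Br)(Br)Br
Why: The Appel reaction converts the primary allylic alcohol to the bromide under near-neutral, cold conditions that should preserve both the olefin geometry and the acetal.

**Step 5**
Reactants: 8 resorcinol
Product: 9 1,3-bis(methoxymethoxy)benzene
Conditions: NaH, MOMCl, DMF, 0 °C → rt
Reagents that add atoms: chloromethyl methyl ether, COCCl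
Why: Williamson-type O-alkylation of the bis-phenoxide gives the bis-MOM ether, whose two acetal oxygens direct metalation to the carbon between them.

**Step 6**
Reactants: 9 1,3-bis(methoxymethoxy)benzene; 7 2-{[(Z)-4-bromo-2-methylbut-2-en-1-yl]oxy}tetrahydro-2H-pyran
Product: 11 2-{[(Z)-4-[2,6-bis(methoxymethoxy)phenyl]-2-methylbut-2-en-1-yl]oxy}tetrahydro-2H-pyran, via aryllithium 10 (not isolated)
Conditions: n-BuLi, THF, 0 °C → rt; CuI (10 mol%), then 7, −40 → 0 °C
Reagents that add atoms: none
Why: Directed ortho-metalation between the two OMOM groups gives the C2 aryllithium, and copper-catalysed SN2 allylation at the CH2Br terminus (the γ-carbon is fully substituted) should form the aryl–CH2 bond without touching the Z olefin.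

**Step 7**
Reactants: 11 2-{[(Z)-4-[2,6-bis(methoxymethoxy)phenyl]-2-methylbut-2-en-1-yl]oxy}tetrahydro-2H-pyran
Product: 12 2-[(Z)-4-hydroxy-3-methylbut-2-en-1-yl]benzene-1,3-diol
Conditions: HCl (2 M), MeOH, rt, under argon
Reagents that add atoms: none
Why: Acid-catalysed acetal methanolysis removes both aryl MOM ethers and the THP ether in one operation at room temperature, where the olefin, deactivated by its allylic oxygen, should not cyclise onto the phenols.

**Step 8**
Reactants: 12 2-[(Z)-4-hydroxy-3-methylbut-2-en-1-yl]benzene-1,3-diol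
Product: 13 (Z)-4-(2,6-dihydroxyphenyl)-2-methylbut-2-en-1-yl acetate
Conditions: Novozym 435 (immobilised Candida antarctica lipase B), vinyl acetate, MTBE, 30 °C
Reagents that add atoms: vinyl acetate, C=COC(C)=O
Why: Lipase-catalysed irreversible transesterification with an enol ester acylates the primary aliphatic hydroxyl far faster than phenolic hydroxyls, so the symmetric diphenol with the side-chain acetate should result.

**Step 9**
Reactants: 14 3,4-dihydroxybenzoic acid
Product: 15 3,4-diacetoxybenzoic acid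
Conditions: Ac2O, pyridine, 0 °C → rt; aqueous HCl work-up
Reagents that add atoms: acetic anhydride, CC(=O)OC(C)=O
Why: Pyridine-promoted O-acetylation of both phenols (any mixed anhydride at the carboxyl group is hydrolysed on work-up) installs the ester protection that later keeps C2 from ionising.

**Step 10**
Reactants: 15 3,4-diacetoxybenzoic acid
Product: 18 tert-butyl 3-(3,4-diacetoxyphenyl)-3-oxopropanoate, via acid chloride 16 (not isolated), via acyl Meldrum's acid 17 (not isolated)
Conditions: (COCl)2, DMF (cat.), CH2Cl2, 0 °C → rt, evaporate; Meldrum's acid, pyridine, CH2Cl2, 0 °C → rt, dilute HCl wash; t-BuOH, toluene, 90 °C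
Reagents that add atoms: Meldrum's acid, CC1(C)OC(=O)CC(=O)O1; tert-butanol, CC(C)(C)O
Why: The acid chloride C-acylates Meldrum's acid, and thermolysis of the adduct with tert-butanol traps the acylketene as the β-keto tert-butyl ester (Oikawa–Yonemitsu synthesis), a sequence without strong base and therefore compatible with the aryl acetates.

**Step 11**
Reactants: 18 tert-butyl 3-(3,4-diacetoxyphenyl)-3-oxopropanoate
Product: 19 tert-butyl (R)-3-(3,4-diacetoxyphenyl)-3-hydroxypropanoate
Conditions: RuCl(p-cymene)[(R,R)-TsDPEN] (1 mol%), HCO2H/Et3N (5:2), EtOAc, 30 °C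
Reagents that add atoms: none
Why: Noyori–Ikariya asymmetric transfer hydrogenation delivers hydride to one face of the aryl ketone through the CH/π-organised six-membered transition state, which with the (R,R)-catalyst should set the carbinol centre as R.

**Step 12**
Reactants: 19 tert-butyl (R)-3-(3,4-diacetoxyphenyl)-3-hydroxypropanoate; 13 (Z)-4-(2,6-dihydroxyphenyl)-2-methylbut-2-en-1-yl acetate
Product: 20 tert-butyl (S)-3-{2-[(Z)-4-acetoxy-3-methylbut-2-en-1-yl]-3-hydroxyphenoxy}-3-(3,4-diacetoxyphenyl)propanoate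
Conditions: 13 (2.5 equiv, excess recovered), PPh3, DIAD (added last), toluene, 0 °C → rt
Reagents that add atoms: none
Why: In this Mitsunobu etherification the phenol displaces the benzylic oxyphosphonium group by SN2 with inversion, turning the R carbinol into the S aryl ether centre that becomes C2, while the symmetric diphenol in excess makes both hydroxyls equivalent and should suppress double etherification.

**Step 13**
Reactants: 20 tert-butyl (S)-3-{2-[(Z)-4-acetoxy-3-methylbut-2-en-1-yl]-3-hydroxyphenoxy}-3-(3,4-diacetoxyphenyl)propanoate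
Product: 21 tert-butyl (S)-3-{3-acetoxy-2-[(Z)-4-acetoxy-3-methylbut-2-en-1-yl]phenoxy}-3-(3,4-diacetoxyphenyl)propanoate
Conditions: Ac2O, pyridine, DMAP (cat.), CH2Cl2, 0 °C → rt
Reagents that add atoms: acetic anhydride, CC(=O)OC(C)=O
Why: DMAP-catalysed acetylation caps the remaining phenol so that it cannot be O-acylated by the acid chloride in the key step.

**Step 14**
Reactants: 21 tert-butyl (S)-3-{3-acetoxy-2-[(Z)-4-acetoxy-3-methylbut-2-en-1-yl]phenoxy}-3-(3,4-diacetoxyphenyl)propanoate
Product: 22 (S)-3-{3-acetoxy-2-[(Z)-4-acetoxy-3-methylbut-2-en-1-yl]phenoxy}-3-(3,4-diacetoxyphenyl)propanoic acid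
Conditions: TFA/CH2Cl2 (1:4), 0 °C
Reagents that add atoms: none
Why: Acidolysis of the tert-butyl ester (E1 loss of isobutene) frees the carboxylic acid without touching the acetates, and the acetoxy-deactivated benzylic ether and olefin should survive cold dilute TFA.

**Step 15**
Reactants: 22 (S)-3-{3-acetoxy-2-[(Z)-4-acetoxy-3-methylbut-2-en-1-yl]phenoxy}-3-(3,4-diacetoxyphenyl)propanoic acid
Product: 24 (2S)-7-acetoxy-8-[(Z)-4-acetoxy-3-methylbut-2-en-1-yl]-2-(3,4-diacetoxyphenyl)chroman-4-one, via acid chloride 23 (not isolated)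
Conditions: (COCl)2, DMF (cat.), CH2Cl2, 0 °C → rt, evaporate; SnCl4 (2.5 equiv), 2,6-di-tert-butyl-4-methylpyridine (1.1 equiv), CH2Cl2, −78 → −20 °C
Reagents that add atoms: none
Why: Oxalyl chloride gives acid chloride 23, which SnCl4 activates to an acylium-type electrophile that attacks C4a of the aryl ether ring, and loss of the ring proton to the hindered pyridine forms the C4–C4a bond. The closest known reaction is the intramolecular Friedel–Crafts acylation of 3-aryloxypropanoyl chlorides to chroman-4-ones. The pyranone ring C closes as a six-membered ring by attack of an arene carbon on the acyl carbon, with the C=O exocyclic to the new ring. No stereocentre is formed; C2, set in step 12, is not a reacting atom, and its retention should be secured by the two catechol acetates, which destabilise a benzylic cation at C2, and by the low temperature, which disfavours β-elimination of the aryloxide. Regioselectivity is secured because the other carbon ortho to O1 (C8) carries the side chain and C4a is also para to the C7 oxygen, whereas closure onto the catechol ring would need a five-membered ring on an acetoxy-deactivated arene. Chemoselectivity toward the trisubstituted olefin rests on its allylic acetoxy group and on trapping of HCl by the pyridine base.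

**Step 16**
Reactants: 24 (2S)-7-acetoxy-8-[(Z)-4-acetoxy-3-methylbut-2-en-1-yl]-2-(3,4-diacetoxyphenyl)chroman-4-one
Product: 25 (2S)-2-(3,4-dihydroxyphenyl)-7-hydroxy-8-[(Z)-4-hydroxy-3-methylbut-2-en-1-yl]chroman-4-one
Conditions: Novozym 435, n-BuOH, THF, 40 °C
Reagents that add atoms: none
Why: Lipase-catalysed alcoholysis transfers all four acetyl groups to butanol at neutral pH, which should avoid the base-induced ring opening to the chalcone that would racemise C2.

**Compound list**
1 | propargyl alcohol | C#CCO | starting material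
2 | (Z)-alkenylmagnesium alkoxide, BrMg–CH=C(CH3)–CH2OMgBr | C/C(CO[Mg]Br)=C/[Mg]Br | intermediate (not isolated)
3 | (Z)-3-iodo-2-methylprop-2-en-1-ol | C/C(CO)=C/I | intermediate
4 | 2-{[(Z)-3-iodo-2-methylprop-2-en-1-yl]oxy}tetrahydro-2H-pyran (racemic at the acetal carbon) | C/C(COC1CCCCO1)=C/I | intermediate
5 | [(Z)-2-methyl-3-(tetrahydro-2H-pyran-2-yloxy)prop-1-en-1-yl]lithium | C/C(COC1CCCCO1)=C/[Li] | intermediate (not isolated)
6 | (Z)-3-methyl-4-(tetrahydro-2H-pyran-2-yloxy)but-2-en-1-ol | C/C(COC1CCCCO1)=C/CO | intermediate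
7 | 2-{[(Z)-4-bromo-2-methylbut-2-en-1-yl]oxy}tetrahydro-2H-pyran | C/C(COC1CCCCO1)=C/CBr | intermediate
8 | resorcinol | Oc1cccc(O)c1 | starting material
9 | 1,3-bis(methoxymethoxy)benzene | COCOc1cccc(OCOC)c1 | intermediate
10 | [2,6-bis(methoxymethoxy)phenyl]lithium | [Li]c1c(OCOC)cccc1OCOC | intermediate (not isolated)
11 | 2-{[(Z)-4-[2,6-bis(methoxymethoxy)phenyl]-2-methylbut-2-en-1-yl]oxy}tetrahydro-2H-pyran | C/C(COC1CCCCO1)=C/Cc1c(OCOC)cccc1OCOC | intermediate
12 | 2-[(Z)-4-hydroxy-3-methylbut-2-en-1-yl]benzene-1,3-diol | C/C(CO)=C/Cc1c(O)cccc1O | intermediate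
13 | (Z)-4-(2,6-dihydroxyphenyl)-2-methylbut-2-en-1-yl acetate | C/C(COC(C)=O)=C/Cc1c(O)cccc1O | intermediate
14 | 3,4-dihydroxybenzoic acid | OC(=O)c1ccc(O)c(O)c1 | starting material
15 | 3,4-diacetoxybenzoic acid | CC(=O)Oc1ccc(C(=O)O)cc1OC(C)=O | intermediate
16 | 3,4-diacetoxybenzoyl chloride | CC(=O)Oc1ccc(C(Cl)=O)cc1OC(C)=O | intermediate (not isolated)
17 | 5-[(3,4-diacetoxyphenyl)(hydroxy)methylidene]-2,2-dimethyl-1,3-dioxane-4,6-dione | CC(=O)Oc1ccc(C(O)=C2C(=O)OC(C)(C)OC2=O)cc1OC(C)=O | intermediate (not isolated)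
18 | tert-butyl 3-(3,4-diacetoxyphenyl)-3-oxopropanoate | CC(=O)Oc1ccc(C(=O)CC(=O)OC(C)(C)C)cc1OC(C)=O | intermediate
19 | tert-butyl (R)-3-(3,4-diacetoxyphenyl)-3-hydroxypropanoate | CC(C)(C)OC(=O)C[C@@H](O)c1ccc(OC(C)=O)c(OC(C)=O)c1 | intermediate
20 | tert-butyl (S)-3-{2-[(Z)-4-acetoxy-3-methylbut-2-en-1-yl]-3-hydroxyphenoxy}-3-(3,4-diacetoxyphenyl)propanoate | CC(C)(C)OC(=O)C[C@H](Oc1cccc(O)c1C/C=C(/C)COC(C)=O)c1ccc(OC(C)=O)c(OC(C)=O)c1 | intermediate
21 | tert-butyl (S)-3-{3-acetoxy-2-[(Z)-4-acetoxy-3-methylbut-2-en-1-yl]phenoxy}-3-(3,4-diacetoxyphenyl)propanoate | CC(C)(C)OC(=O)C[C@H](Oc1cccc(OC(C)=O)c1C/C=C(/C)COC(C)=O)c1ccc(OC(C)=O)c(OC(C)=O)c1 | intermediate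
22 | (S)-3-{3-acetoxy-2-[(Z)-4-acetoxy-3-methylbut-2-en-1-yl]phenoxy}-3-(3,4-diacetoxyphenyl)propanoic acid | OC(=O)C[C@H](Oc1cccc(OC(C)=O)c1C/C=C(/C)COC(C)=O)c1ccc(OC(C)=O)c(OC(C)=O)c1 | intermediate (key-step precursor)
23 | (S)-3-{3-acetoxy-2-[(Z)-4-acetoxy-3-methylbut-2-en-1-yl]phenoxy}-3-(3,4-diacetoxyphenyl)propanoyl chloride | ClC(=O)C[C@H](Oc1cccc(OC(C)=O)c1C/C=C(/C)COC(C)=O)c1ccc(OC(C)=O)c(OC(C)=O)c1 | intermediate (not isolated)
24 | (2S)-7-acetoxy-8-[(Z)-4-acetoxy-3-methylbut-2-en-1-yl]-2-(3,4-diacetoxyphenyl)chroman-4-one | C/C(=C/Cc1c(OC(C)=O)ccc2c1O[C@H](c1ccc(OC(C)=O)c(OC(C)=O)c1)CC2=O)COC(C)=O | intermediate (key-step product)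
25 | (2S)-2-(3,4-dihydroxyphenyl)-7-hydroxy-8-[(Z)-4-hydroxy-3-methylbut-2-en-1-yl]chroman-4-one | C/C(=C/Cc1c(O)ccc2c1O[C@H](c1ccc(O)c(O)c1)CC2=O)CO | target

**Step count**
Total: 16 steps. Longest linear sequence: 12 steps (1–4, 6–8, 12–16, from propargyl alcohol).

**Steps most likely to fail**

Step 15 (key step). The Lewis acid may ionise the benzylic C2–O bond or induce β-elimination of the aryloxide from the activated acyl group, which would erode or destroy the C2 configuration. The HCl/SnCl4 couple may protonate the side-chain olefin, and the acetoxy-bearing ring may acylate too slowly. The fallback activates the arene so that no Lewis acid is needed. It sets out from 20: the free phenol is silylated (TIPSOTf, 2,6-lutidine, CH2Cl2, −78 °C) to tert-butyl (S)-3-{2-[(Z)-4-acetoxy-3-methylbut-2-en-1-yl]-3-(triisopropylsilyloxy)phenoxy}-3-(3,4-diacetoxyphenyl)propanoate F1. Cold TFA/CH2Cl2 then gives the corresponding acid F2, and oxalyl chloride with catalytic DMF gives the acid chloride F3. Dissolved in hexafluoroisopropanol at room temperature, F3 should cyclise without any promoter (the known HFIP-promoted intramolecular Friedel–Crafts acylation of activated arenes, here helped by the silyloxy group para to C4a) to the 7-triisopropylsilyloxy flavanone triacetate F4. Et3N·3HF in THF removes the silyl group to give the 7-hydroxy flavanone triacetate F5, which under the conditions of step 16 comes back to the route at 25.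

Step 12. The oxyphosphonium intermediate may lose a proton from the acidic α-CH2 and dehydrate to the cinnamate (E1cB) faster than it is displaced, and partial ionisation would erode the inversion. The fallback removes the acidifying carbonyl before the etherification. It sets out from 19: TFA/CH2Cl2 gives (R)-3-(3,4-diacetoxyphenyl)-3-hydroxypropanoic acid F6, and BH3·SMe2 in THF at 0 °C reduces the carboxylic acid chemoselectively to (R)-1-(3,4-diacetoxyphenyl)propane-1,3-diol F7. TBSCl/Et3N/DMAP silylates the primary hydroxyl to (R)-3-(tert-butyldimethylsilyloxy)-1-(3,4-diacetoxyphenyl)propan-1-ol F8. The Mitsunobu reaction with 13 under the step 12 conditions (a 1-aryl-3-oxypropan-1-ol without an acidifying group next to the carbinol) should then give the (S)-aryl ether with a free phenol F9. Ac2O/pyridine gives its aryl acetate F10, HF·pyridine in THF frees the primary alcohol F11, and TEMPO/PhI(OAc)2 in aqueous acetonitrile oxidises it to the acid, coming back to the route at 22.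

Step 16. Enzymatic cleavage may stall at the hindered C7 acetate next to the C8 chain and leave partially acetylated mixtures, and prolonged exposure raises the chance of ring opening to the chalcone. The fallback is a two-stage chemical deacylation from 24. Ammonium acetate in aqueous methanol at room temperature, a neutral reagent selective for aryl acetates, should give (2S)-8-[(Z)-4-acetoxy-3-methylbut-2-en-1-yl]-2-(3,4-dihydroxyphenyl)-7-hydroxychroman-4-one F12. Acid-catalysed methanolysis (HCl generated from acetyl chloride in MeOH, 0 °C → rt) then removes the primary allylic acetate and comes back to the route at 25; acid is chosen because the flavanone centre is far more stable to dilute acid than to base.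

**Further compounds**
F1 | step 15 | tert-butyl (S)-3-{2-[(Z)-4-acetoxy-3-methylbut-2-en-1-yl]-3-(triisopropylsilyloxy)phenoxy}-3-(3,4-diacetoxyphenyl)propanoate | CC(C)(C)OC(=O)C[C@H](Oc1cccc(O[Si](C(C)C)(C(C)C)C(C)C)c1C/C=C(/C)COC(C)=O)c1ccc(OC(C)=O)c(OC(C)=O)c1
F2 | step 15 | (S)-3-{2-[(Z)-4-acetoxy-3-methylbut-2-en-1-yl]-3-(triisopropylsilyloxy)phenoxy}-3-(3,4-diacetoxyphenyl)propanoic acid | OC(=O)C[C@H](Oc1cccc(O[Si](C(C)C)(C(C)C)C(C)C)c1C/C=C(/C)COC(C)=O)c1ccc(OC(C)=O)c(OC(C)=O)c1
F3 | step 15 | (S)-3-{2-[(Z)-4-acetoxy-3-methylbut-2-en-1-yl]-3-(triisopropylsilyloxy)phenoxy}-3-(3,4-diacetoxyphenyl)propanoyl chloride | ClC(=O)C[C@H](Oc1cccc(O[Si](C(C)C)(C(C)C)C(C)C)c1C/C=C(/C)COC(C)=O)c1ccc(OC(C)=O)c(OC(C)=O)c1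
F4 | step 15 | (2S)-8-[(Z)-4-acetoxy-3-methylbut-2-en-1-yl]-2-(3,4-diacetoxyphenyl)-7-(triisopropylsilyloxy)chroman-4-one | C/C(=C/Cc1c(O[Si](C(C)C)(C(C)C)C(C)C)ccc2c1O[C@H](c1ccc(OC(C)=O)c(OC(C)=O)c1)CC2=O)COC(C)=O
F5 | step 15 | (2S)-8-[(Z)-4-acetoxy-3-methylbut-2-en-1-yl]-2-(3,4-diacetoxyphenyl)-7-hydroxychroman-4-one | C/C(=C/Cc1c(O)ccc2c1O[C@H](c1ccc(OC(C)=O)c(OC(C)=O)c1)CC2=O)COC(C)=O
F6 | step 12 | (R)-3-(3,4-diacetoxyphenyl)-3-hydroxypropanoic acid | OC(=O)C[C@@H](O)c1ccc(OC(C)=O)c(OC(C)=O)c1
F7 | step 12 | (R)-1-(3,4-diacetoxyphenyl)propane-1,3-diol | OCC[C@@H](O)c1ccc(OC(C)=O)c(OC(C)=O)c1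
F8 | step 12 | (R)-3-(tert-butyldimethylsilyloxy)-1-(3,4-diacetoxyphenyl)propan-1-ol | CC(C)(C)[Si](C)(C)OCC[C@@H](O)c1ccc(OC(C)=O)c(OC(C)=O)c1
F9 | step 12 | (Z)-4-{2-[(S)-3-(tert-butyldimethylsilyloxy)-1-(3,4-diacetoxyphenyl)propoxy]-6-hydroxyphenyl}-2-methylbut-2-en-1-yl acetate | CC(C)(C)[Si](C)(C)OCC[C@H](Oc1cccc(O)c1C/C=C(/C)COC(C)=O)c1ccc(OC(C)=O)c(OC(C)=O)c1
F10 | step 12 | (Z)-4-{2-acetoxy-6-[(S)-3-(tert-butyldimethylsilyloxy)-1-(3,4-diacetoxyphenyl)propoxy]phenyl}-2-methylbut-2-en-1-yl acetate | CC(C)(C)[Si](C)(C)OCC[C@H](Oc1cccc(OC(C)=O)c1C/C=C(/C)COC(C)=O)c1ccc(OC(C)=O)c(OC(C)=O)c1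
F11 | step 12 | (Z)-4-{2-acetoxy-6-[(S)-1-(3,4-diacetoxyphenyl)-3-hydroxypropoxy]phenyl}-2-methylbut-2-en-1-yl acetate | OCC[C@H](Oc1cccc(OC(C)=O)c1C/C=C(/C)COC(C)=O)c1ccc(OC(C)=O)c(OC(C)=O)c1
F12 | step 16 | (2S)-8-[(Z)-4-acetoxy-3-methylbut-2-en-1-yl]-2-(3,4-dihydroxyphenyl)-7-hydroxychroman-4-one | C/C(=C/Cc1c(O)ccc2c1O[C@H](c1ccc(O)c(O)c1)CC2=O)COC(C)=O
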